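**Plan**

- Retrosynthesis: the ring carboxyl is carried as CH2OSi, the lactone acyl C–O bond is opened, and two C–C bonds are then cut together: methylidene-bearing ring carbon to lactone carbonyl carbon, and carboxyl-bearing ring CH to chain-bearing O–CH. This leaves allene 11, methyl chloroformate and aldehyde 8, with boron as a temporary helper. The chain is cut next to its alkyne precursor (acetylide alkylation).
- Feature used: in the oxolan-2-one ring the methylidene-bearing carbon sits between the carbonyl carbon and the carboxyl-bearing CH, which is bonded to the O–CH carbon. These carbons plus the =CH2 are the skeleton of a propadiene, whose central carbon can take a carboxyl carbon while its substituted end acts as an allyl nucleophile toward an aldehyde.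
- Forward: chain aldehyde 8 (steps 1–5), allene 11 (step 6), one-flask union that also closes the lactone ring (step 7), oxidation of CH2OSi to CO2H (step 8), desilylation (step 9).
- Stereochemistry: the side-chain carbinol comes from (S)-pent-4-yn-2-ol. The ring O–CH centre is set by the chiral phosphoric acid, and the cis relation by the chair transition state of the (E)-allylboronate.

Key step: step 7

Remark: (R)-TRIP is assumed to keep, with the ester-bearing allylboronate 12, the facial preference it shows with simple pinacol allylboronates; if the sense were reversed, (S)-TRIP would be used in the same way.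

**Route**

Step 1
Reactants: 1 (S)-pent-4-yn-2-ol
Product: 2 (S)-tert-butyl(pent-4-yn-2-yloxy)diphenylsilane
Conditions: TBDPSCl, imidazole, DMF, rt
Reagents that add atoms: tert-butyl(chloro)diphenylsilane, CC(C)(C)[Si](Cl)(c1ccccc1)c1ccccc1
Why: Imidazole-promoted silyl ether formation at the secondary alcohol; the stereocentre is not touched.

Step 2
Reactants: 3 11-bromoundecan-1-ol
Product: 4 benzyl 11-bromoundecyl ether
Conditions: BnOC(=NH)CCl3, TfOH (cat.), CH2Cl2–cyclohexane, 0 °C to rt
Reagents that add atoms: benzyl 2,2,2-trichloroacetimidate, N=C(OCc1ccccc1)C(Cl)(Cl)Cl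
Why: Acid-catalysed benzylation with a trichloroacetimidate avoids forming an alkoxide beside the primary bromide.

Step 3
Reactants: 2 (S)-tert-butyl(pent-4-yn-2-yloxy)diphenylsilane; 4 benzyl 11-bromoundecyl ether
Product: 6 (S)-{[16-(benzyloxy)hexadec-4-yn-2-yl]oxy}(tert-butyl)diphenylsilane, via lithium acetylide 5 (not isolated)
Conditions: n-BuLi, THF, −78 °C; then 4, DMPU, −78 °C to rt
Reagents that add atoms: none
Why: SN2 alkylation of a lithium acetylide with a primary alkyl bromide should join the two chain pieces without touching the stereocentre.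

Step 4
Reactants: 6 (S)-{[16-(benzyloxy)hexadec-4-yn-2-yl]oxy}(tert-butyl)diphenylsilane
Product: 7 (S)-15-[(tert-butyldiphenylsilyl)oxy]hexadecan-1-ol
Conditions: H2 (1 atm), 10% Pd/C, EtOAc–EtOH, rt
Reagents that add atoms: none
Why: Heterogeneous catalytic hydrogenation should saturate the alkyne and hydrogenolyse the benzyl ether in one operation while the silyl ether survives.

Step 5
Reactants: 7 (S)-15-[(tert-butyldiphenylsilyl)oxy]hexadecan-1-ol
Product: 8 (S)-15-[(tert-butyldiphenylsilyl)oxy]hexadecanal
Conditions: TEMPO (cat.), PhI(OAc)2, CH2Cl2, rt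
Reagents that add atoms: none
Why: Nitroxyl-catalysed oxidation of a primary alcohol should stop at the aldehyde under neutral conditions.

Step 6
Reactants: 9 tert-butyldimethyl(prop-2-yn-1-yloxy)silane
Product: 11 (buta-2,3-dien-1-yloxy)(tert-butyl)dimethylsilane, via propargylic amine 10 (not isolated)
Conditions: (CH2O)n, CuBr, i-Pr2NH, 1,4-dioxane, reflux
Reagents that add atoms: formaldehyde (as paraformaldehyde), C=O
Why: Crabbé homologation: the Mannich reaction gives amine 10, whose copper-assisted 1,5-hydride shift and fragmentation should give the terminal allene.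

Step 7
Reactants: 11 (buta-2,3-dien-1-yloxy)(tert-butyl)dimethylsilane; 8 (S)-15-[(tert-butyldiphenylsilyl)oxy]hexadecanal
Product: 14 (4R,5S)-4-{[(tert-butyldimethylsilyl)oxy]methyl}-5-{(14S)-14-[(tert-butyldiphenylsilyl)oxy]pentadecyl}-3-methylideneoxolan-2-one, via allylboronate 12 (not isolated), via borate ester 13 (not isolated)
Conditions: 11 (1.5 equiv), PdCl2(MeCN)2 (5 mol %), B2pin2, ClCO2Me, toluene, 80 °C; volatiles stripped in vacuo; then 8, (R)-TRIP (10 mol %), 4 Å MS, toluene, −30 °C to rt; then 40 °C; direct chromatography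
Reagents that add atoms: methyl chloroformate, COC(=O)Cl; bis(pinacolato)diboron, CC1(C)OB(OC1(C)C)B1OC(C)(C)C(C)(C)O1 (its boron stays in 12 and 13 only, none in 14)
Why: Proposed new method: zerovalent palladium (from PdCl2(MeCN)2 and B2pin2) inserts into the C–Cl bond of ClCO2Me, the MeO2C–Pd unit adds across the terminal C=C of allene 11 with the ester carbon going to the central allene carbon (first C–C bond), and boryl transfer to the π-allyl gives allylboronate 12, which after removal of Cl–Bpin adds to aldehyde 8 through a phosphoric-acid-bound six-membered chair (second C–C bond) to give borate 13. The closest known reaction types are the palladium-catalysed acylboration of allenes with acid chlorides and diboron, the tandem allylboration–lactonisation of 2-alkoxycarbonyl allylboronates and the chiral-phosphoric-acid-catalysed allylboration of aldehydes with pinacol allylboronates; the use of a chloroformate and the telescoping of the three are new. The lactone ring closes by 5-exo-trig attack of the O–B oxygen of 13 on the acrylate carbonyl with loss of MeO–Bpin. The O–CH ring centre should be set by (R)-TRIP, which is expected to expose the Re face of the aldehyde as with simpler allylboronates, and the neighbouring ring centre by the (E) geometry of 12: the CH2OTBS group cis to CH2Bpin is axial in the chair and ends syn to the new oxygen, hence cis on the ring. The step needs ester delivery to the central carbon, boron delivery to the unsubstituted terminus and one alkene geometry; approach of palladium anti to the CH2OTBS substituent of the allene, the lower hindrance of the CH2 terminus and the thermodynamic preference for the ester trans to that substituent should secure them.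

Step 8
Reactants: 14 (4R,5S)-4-{[(tert-butyldimethylsilyl)oxy]methyl}-5-{(14S)-14-[(tert-butyldiphenylsilyl)oxy]pentadecyl}-3-methylideneoxolan-2-one
Product: 17 (2S,3S)-2-{(14S)-14-[(tert-butyldiphenylsilyl)oxy]pentadecyl}-4-methylidene-5-oxooxolane-3-carboxylic acid, via hydroxymethyl lactone 15 (not isolated), via formyl lactone 16 (not isolated)
Conditions: CrO3, aq. H2SO4 (Jones reagent), acetone, 0 °C to rt
Reagents that add atoms: water, O
Why: Jones oxidation: the acid should cleave the primary silyl ether, and chromic acid should take alcohol 15 through the hydrate of aldehyde 16 to the acid, while the bulky secondary TBDPS ether and the acrylate survive and the acidic medium leaves the cis ring centres in place.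

Step 9
Reactants: 17 (2S,3S)-2-{(14S)-14-[(tert-butyldiphenylsilyl)oxy]pentadecyl}-4-methylidene-5-oxooxolane-3-carboxylic acid
Product: 18 (2S,3S)-2-[(14S)-14-hydroxypentadecyl]-4-methylidene-5-oxooxolane-3-carboxylic acid
Conditions: HF·pyridine, THF, 0 °C to rt
Reagents that add atoms: none
Why: Fluoride-mediated silyl ether cleavage under acidic, non-basic conditions should leave the base-sensitive cis lactone acid and its exocyclic alkene untouched.

**Compound list**

1 | (S)-pent-4-yn-2-ol | C#CC[C@H](C)O | starting material
2 | (S)-tert-butyl(pent-4-yn-2-yloxy)diphenylsilane | C#CC[C@H](C)O[Si](c1ccccc1)(c1ccccc1)C(C)(C)C | intermediate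
3 | 11-bromoundecan-1-ol | OCCCCCCCCCCCBr | starting material
4 | benzyl 11-bromoundecyl ether | BrCCCCCCCCCCCOCc1ccccc1 | intermediate
5 | lithium acetylide of 2 (not isolated) | [Li]C#CC[C@H](C)O[Si](c1ccccc1)(c1ccccc1)C(C)(C)C | intermediate
6 | (S)-{[16-(benzyloxy)hexadec-4-yn-2-yl]oxy}(tert-butyl)diphenylsilane | c1ccccc1COCCCCCCCCCCCC#CC[C@H](C)O[Si](c1ccccc1)(c1ccccc1)C(C)(C)C | intermediate
7 | (S)-15-[(tert-butyldiphenylsilyl)oxy]hexadecan-1-ol | OCCCCCCCCCCCCCC[C@H](C)O[Si](c1ccccc1)(c1ccccc1)C(C)(C)C | intermediate
8 | (S)-15-[(tert-butyldiphenylsilyl)oxy]hexadecanal | O=CCCCCCCCCCCCCC[C@H](C)O[Si](c1ccccc1)(c1ccccc1)C(C)(C)C | intermediate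
9 | tert-butyldimethyl(prop-2-yn-1-yloxy)silane | C#CCO[Si](C)(C)C(C)(C)C | starting material
10 | 4-[(tert-butyldimethylsilyl)oxy]-N,N-di(propan-2-yl)but-2-yn-1-amine (not isolated) | CC(C)N(CC#CCO[Si](C)(C)C(C)(C)C)C(C)C | intermediate
11 | (buta-2,3-dien-1-yloxy)(tert-butyl)dimethylsilane | C=C=CCO[Si](C)(C)C(C)(C)C | intermediate
12 | methyl (2E)-4-[(tert-butyldimethylsilyl)oxy]-2-[(4,4,5,5-tetramethyl-1,3,2-dioxaborolan-2-yl)methyl]but-2-enoate (not isolated) | COC(=O)/C(=C/CO[Si](C)(C)C(C)(C)C)CB1OC(C)(C)C(C)(C)O1 | intermediate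
13 | methyl (3R,4S,18S)-3-{[(tert-butyldimethylsilyl)oxy]methyl}-18-[(tert-butyldiphenylsilyl)oxy]-2-methylidene-4-[(4,4,5,5-tetramethyl-1,3,2-dioxaborolan-2-yl)oxy]nonadecanoate (not isolated) | C=C(C(=O)OC)[C@H](CO[Si](C)(C)C(C)(C)C)[C@@H](OB1OC(C)(C)C(C)(C)O1)CCCCCCCCCCCCC[C@H](C)O[Si](c1ccccc1)(c1ccccc1)C(C)(C)C | intermediate
14 | (4R,5S)-4-{[(tert-butyldimethylsilyl)oxy]methyl}-5-{(14S)-14-[(tert-butyldiphenylsilyl)oxy]pentadecyl}-3-methylideneoxolan-2-one (cis) | C=C1C(=O)O[C@@H](CCCCCCCCCCCCC[C@H](C)O[Si](c2ccccc2)(c2ccccc2)C(C)(C)C)[C@H]1CO[Si](C)(C)C(C)(C)C | intermediate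
15 | (4R,5S)-5-{(14S)-14-[(tert-butyldiphenylsilyl)oxy]pentadecyl}-4-(hydroxymethyl)-3-methylideneoxolan-2-one (not isolated) | C=C1C(=O)O[C@@H](CCCCCCCCCCCCC[C@H](C)O[Si](c2ccccc2)(c2ccccc2)C(C)(C)C)[C@H]1CO | intermediate
16 | (2S,3S)-2-{(14S)-14-[(tert-butyldiphenylsilyl)oxy]pentadecyl}-4-methylidene-5-oxooxolane-3-carbaldehyde (not isolated) | C=C1C(=O)O[C@@H](CCCCCCCCCCCCC[C@H](C)O[Si](c2ccccc2)(c2ccccc2)C(C)(C)C)[C@H]1C=O | intermediate
17 | (2S,3S)-2-{(14S)-14-[(tert-butyldiphenylsilyl)oxy]pentadecyl}-4-methylidene-5-oxooxolane-3-carboxylic acid | C=C1C(=O)O[C@@H](CCCCCCCCCCCCC[C@H](C)O[Si](c2ccccc2)(c2ccccc2)C(C)(C)C)[C@H]1C(=O)O | intermediate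
18 | (2S,3S)-2-[(14S)-14-hydroxypentadecyl]-4-methylidene-5-oxooxolane-3-carboxylic acid | C=C1C(=O)O[C@@H](CCCCCCCCCCCCC[C@H](C)O)[C@H]1C(=O)O | target

**Step count and risks**

Total steps: 9. Longest linear sequence: 7 (steps 1, 3, 4, 5, 7, 8, 9).

Step 7. Stage one may fail by loss of CO from the methoxycarbonyl–palladium species or by β-silyloxy elimination in the π-allyl. Stage two may fail by poor facial selectivity if residual chloroborane or palladium salts drive a background addition. The fallback makes the two bonds in separate, known operations. It sets out from allene 11 and aldehyde 8. A copper-catalysed enantioselective borylative allene–aldehyde coupling (CuCl, NaOt-Bu, chiral bisphosphine with the antipode chosen for Re-face attack, B2pin2, THF) should pass through a (Z)-2-boryl-allylcopper chair and give the syn alcohol (3R,4S,18S)-3-{[(tert-butyldimethylsilyl)oxy]methyl}-18-[(tert-butyldiphenylsilyl)oxy]-2-(4,4,5,5-tetramethyl-1,3,2-dioxaborolan-2-yl)nonadec-1-en-4-ol F1. Iododeboronation (NaOH, I2, THF–water) would give (3R,4S,18S)-3-{[(tert-butyldimethylsilyl)oxy]methyl}-18-[(tert-butyldiphenylsilyl)oxy]-2-iodononadec-1-en-4-ol F2. Palladium-catalysed carbonylative lactonisation (Pd(PPh3)4, CO, K2CO3, MeCN, 60 °C) would close the ring and come back to the route at lactone 14.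

Step 8. The strongly acidic medium may epimerise the carboxyl-bearing ring carbon through the enolisable formyl lactone 16, or let the lactone acyl group migrate to the freed primary hydroxyl of 15. The fallback sets out from 14 and separates the two events. Mild methanolysis of the primary silyl ether (PPTS, MeOH, 0 °C) would give hydroxymethyl lactone 15, which is isolated. A buffered nitroxyl–chlorite oxidation (TEMPO, NaOCl cat., NaClO2, pH 6.7 phosphate buffer, MeCN) would then take it to the acid and come back to the route at 17.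

Step 9. Cleavage of the hindered secondary silyl ether may be slow, and long exposure of the free acid may let the exocyclic double bond move into the ring or the cis centres epimerise. The fallback sets out from 14 and removes both silyl groups at the neutral lactone stage (Bu4NF buffered with AcOH, THF). This would give (4R,5S)-5-[(14S)-14-hydroxypentadecyl]-4-(hydroxymethyl)-3-methylideneoxolan-2-one F3. A primary-selective nitroxyl oxidation (TEMPO, PhI(OAc)2, MeCN–water) would then oxidise only the CH2OH group and come back to the route at the target 18.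

Further compounds
F1 | step 7 | (3R,4S,18S)-3-{[(tert-butyldimethylsilyl)oxy]methyl}-18-[(tert-butyldiphenylsilyl)oxy]-2-(4,4,5,5-tetramethyl-1,3,2-dioxaborolan-2-yl)nonadec-1-en-4-ol | C=C(B1OC(C)(C)C(C)(C)O1)[C@H](CO[Si](C)(C)C(C)(C)C)[C@@H](O)CCCCCCCCCCCCC[C@H](C)O[Si](c1ccccc1)(c1ccccc1)C(C)(C)C
F2 | step 7 | (3R,4S,18S)-3-{[(tert-butyldimethylsilyl)oxy]methyl}-18-[(tert-butyldiphenylsilyl)oxy]-2-iodononadec-1-en-4-ol | C=C(I)[C@H](CO[Si](C)(C)C(C)(C)C)[C@@H](O)CCCCCCCCCCCCC[C@H](C)O[Si](c1ccccc1)(c1ccccc1)C(C)(C)C
F0 | step 8 | none | none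
F3 | step 9 | (4R,5S)-5-[(14S)-14-hydroxypentadecyl]-4-(hydroxymethyl)-3-methylideneoxolan-2-one | C=C1C(=O)O[C@@H](CCCCCCCCCCCCC[C@H](C)O)[C@H]1CO
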